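## Structural features

The target is a germacranolide of the heliangolide type: a ten-membered carbocycle (C1–C10) with an α-methylene-γ-butyrolactone trans-fused across C6–C7 (O6–C12, C7–C11, exocyclic C13). The ring holds a Z-trisubstituted C4=C5 olefin whose C4 carries the C15 hydroxymethyl group, an E-derived epoxide on C1–C10 with the C14 methyl on C10, a secondary allylic alcohol at C3 and an isobutyrate at C8. Of the six stereocentres, C6, C7 and C8 are contiguous, C1 and C10 form the epoxide pair, and C3 stands alone, separated from C8 by the C2–C1–C10–C9 isoprenoid unit, so neither end can direct the other. The fragile groups are the methylene lactone (Michael acceptor, base-labile), the trisubstituted epoxide (open to transannular attack by the C3 hydroxyl or the C4=C5 olefin under acid), the C6–C7–C8 β-acyloxy array (acyl shift, elimination) and the two allylic alcohols. The real difficulty is threefold: closing a strained ten-membered ring, fixing the ring-cis geometry of C4=C5 although C4 bears two different oxygenated carbons, and placing two homoallylic carbinols (C3, C8) on either side of a 1(10)E olefin, a pattern that ordinary allyl additions do not give. The key step uses the fact that C6 is at once the lactone carbinol and the allylic neighbour of C5: a C5 alkenyl iodide of fixed geometry and a C6 aldehyde close the ring by C5–C6 bond formation and deliver the lactone oxygen in the same event.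

## Logic of the disconnections

42 to 41: the O3–Si and O15–Si bonds are cut. The two allylic hydroxyls are masked so that the primary C15 alcohol cannot compete with C12 in the lactone oxidation. The forward step must remove two silyl ethers without opening the epoxide or touching the lactone and the ester.

41 to 38: the lactone is opened to a 2-methylene-1,4-diol (C12 taken down to the alcohol level, O6–C12 cut). The Michael acceptor is thereby made last. The oxidant must prefer the primary allylic C12 alcohol over the secondary allylic C6 alcohol and then oxidise the lactol.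

38 to 37: the O12–benzyl bond is cut. C12 must be protected during ring closure, because a free C12 hydroxyl would form a lactol with the C6 aldehyde. The removal must be neutral and oxidative, orthogonal to silyl ethers, ester and epoxide.

37 to 35: the C5–C6 bond is cut. This removes the ring and one stereocentre and leaves an open chain in which the other five centres and both olefin geometries are already in place. The forward step needs a C–C bond formation that tolerates ester, epoxide and an epimerisable aldehyde, and it must create C6 with oxygen anti to the C7 branch.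

35 to 34 to 33: the C6 oxidation level and the O6–Si bond. The aldehyde is doubly activated at C7 and β to the ester, so it is generated in the last operation before ring closure, from a primary silyl ether that can be removed in the presence of the other two.

33 to 32: the two C–O bonds of the epoxide. The E-olefin survives all C–C bond formations, whereas an epoxide next to a C8 aldehyde would eliminate. The forward step must choose one of three olefins and one face by reagent control.

32 to 30 and 31: the O8–acyl bond is cut, a simple esterification placed before epoxidation so that the C8 alkoxide cannot open the epoxide.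

30 to 19 and 28: the C7–C8 bond is cut. One allylboration sets C7 and C8 together and joins the two halves. Because C3 is too remote to help, the catalyst must choose the aldehyde face, and the reagent geometry must give the syn relation of the C6 carbon and O8.

28 to 25 and 26, then 24, 22, 20 and 21: the C11–C13 bond is cut (sp2–sp3 coupling with retention), then C11–I and C7–H across an alkyne. Hydroxyl-directed trans-hydroalumination of the butynediol monoether fixes the olefin geometry that the allylboration needs.

19 to 18, 16, then 13 and 14: C8 is removed (C8–O, then C8=C9). A linear C9 nucleophile cannot be added to a C8 aldehyde with control of regiochemistry, so C8 is added as a methylene and oxidised at its terminus. The hydroboration must select the monosubstituted end of a diene.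

13 to 12: C5–I is traced back to C5–Si. The iodide is introduced by ipso substitution at the one stage where no other electron-rich olefin is present.

12 to 10 and 11: the C1=C10 bond is cut. Cross metathesis with an α-methyl enal gives the E-trisubstituted olefin and brings C9, C10 and C14.

10 to 9, then 6 and 7: O3–Si, then C2–C3. Catalytic asymmetric allylation of the enal sets C3.

6 to 3 and 4, then 1 and 2: the C3–C4 bond (formyl carbon on the alkenyl anion), then C4–Sn and C5–Si across the alkyne. Cis addition of the Si–Sn bond is what places the later iodine cis to C3 and trans to C15. A one-pot iodide/propiolate/aldehyde coupling that forms C3–C4 and C5–I together was set aside: it puts iodine cis to the ester carbon, so after reduction of the ester to C15 the iodine would be trans to C3, the wrong geometry for a ring-cis olefin.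

## Other disconnections considered

Alternative 1: The cut runs through C1–C4 and C5–C10. The ten-membered dienone ester A1 is traced back to the tricycle A2, in which a cyclohexanone and a four-membered ring share a central cyclobutane. In the forward direction, flash vacuum thermolysis of A2 would break those two bonds, release the strain of two fused four-membered rings and leave C1=C10 and C4=C5 inside the new ring.
- In favour: the ring is made from small rings without high dilution and without organometallic reagents, and A1 should be reached in fewer steps than 37. On ring construction as such it is the equal or the better of the chosen plan.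
- Against: A1 carries only the C8 centre. C3 has no oxygen, C7 has no three-carbon branch and C6 is a ketone, so five centres, the lactone and the epoxide must all be made afterwards on a flexible ring. The fragmentation is stepwise, so the olefin geometries are not guaranteed, and the 1,5-diene of A1 could undergo Cope rearrangement to a divinylcyclohexane at the temperature of its formation.
- Comparison: structurally, the chosen plan closes the ring with every centre but C6 in place, whereas Alternative 1 closes it almost bare. Mechanistically, the thermolysis creates no stereocentre and so avoids the facial question at C6 (a point in its favour), but it moves that question to a later ketone reduction. In step economy it is better before the ring and probably worse overall.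

Alternative 2: The cut removes C12, that is the C11–C12 and C12–O6 bonds. The bis-silyl ether A3, which is identical with 41, is traced back to the ten-membered trans-2-ethynyl alcohol A4. In the forward direction, PdCl2 and thiourea under CO would convert the C6 hydroxyl into an alkoxycarbonyl–palladium species (divalent palladium), the alkyne would insert cis, and protonolysis would leave the exocyclic methylene.
- In favour: the methylene lactone appears in one operation, with no C12 protecting group, no debenzylation and no oxidation. After ring closure it is one step shorter than the chosen plan, which is a real advantage. The trans relation it requires is the one present in 37.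
- Against: it does not form the ten-membered ring, so A4 still needs a macrocyclisation. If that were the same Ni/Cr closure, the aldehyde would be α-ethynyl, more prone to allene formation and epimerisation than 35, and a terminal alkyne is a liability towards zerovalent nickel. Lewis-acidic divalent palladium with an epoxide and allylic silyl ethers is a further risk.
- Comparison: it is a tactic for the lactone, not a competitor for the ring bond. On the lactone it is the equal or the better of the diol oxidation. On the ring it adds nothing and makes the closure substrate more fragile.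

Alternative 3: The cut forms C8–C9 while a C1–C6 bond, present only in the six-membered precursor, breaks. The dienone A5 is traced back to the divinylcyclohexenol A6. In the forward direction, the potassium alkoxide of A6 (KH, 18-crown-6) would undergo an anionic oxy-Cope shift through a chair, giving the ring-enlarged enolate and then A5.
- In favour: the chair should fix the 1(10)E geometry and the C8 centre (as a silyl group, later oxidised with retention) in one step. The Z olefin is inherited from the six-membered ring, the C3 silyl ether is in place, no dilution is needed, and the C7 enolate is formed regiospecifically for alkylation. On predictability of the stereochemistry at ring formation it is better than the chosen plan.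
- Against: in A5, C15 is a methyl group and would need a late, selective allylic oxidation next to a second allylic methyl. The C11–C13 unit and the lactone are missing and C6 is a ketone. Oxidising the C–Si bond needs electrophilic or peracid conditions in the presence of two trisubstituted olefins. A6 itself needs several steps from the chiral pool.
- Comparison: structurally it delivers less of the oxidation pattern than 37. Mechanistically a concerted sigmatropic shift is more reliable than a chromium addition whose facial sense is open. In step economy the ring comes early, but the functionalisation afterwards should make the whole longer.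

Key step: step 19

Remarks before the steps:
- Abbreviations: TBSO = tert-butyldimethylsilyloxy, TESO = triethylsilyloxy, PMBO = 4-methoxybenzyloxy, Bpin = 4,4,5,5-tetramethyl-1,3,2-dioxaborolan-2-yl, (S)-TRIP = (S)-3,3'-bis(2,4,6-triisopropylphenyl)-1,1'-binaphthyl-2,2'-diyl hydrogen phosphate. Germacrane numbering (C1–C15) is used for positions in all intermediates.
- Assumption on the chemistry: the (R)-enantiomer of this phosphoric acid is taken to direct pinacol allylboronates to the Re face of aldehydes, so the (S)-acid is specified for the two Si-face additions (steps 3 and 14).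
- Check of structures: 35 and 37 were compared with 42 centre by centre (C1, C3, C7, C8, C10 and the C4=C5 geometry) and agree; no structure needed correction. Two points of reasoning are set right. The iodoolefin geometry comes from cis Si–Sn addition, for the reason given in the last disconnection paragraph. The facial sense at C6 is not taken as secured by an open-chain Felkin–Anh argument (see step 19).

Step 1
Reactants: 1 tert-butyldimethyl(prop-2-yn-1-yloxy)silane; 2 trimethyl(tributylstannyl)silane
Product: 3 (Z)-tert-butyldimethyl{[2-(tributylstannyl)-3-(trimethylsilyl)prop-2-en-1-yl]oxy}silane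
Conditions: Pd(PPh3)4 (2 mol %), THF, 65 °C
Reagents that add atoms: none
Why: Zerovalent palladium inserts into the Si–Sn bond and the terminal alkyne undergoes cis silastannation, with tin on the internal carbon (C4) and silicon on the terminal carbon (C5). The cis relation of Si and Sn is the origin of the later cis relation of iodine and C3.

Step 2
Reactants: 3 (Z)-tert-butyldimethyl{[2-(tributylstannyl)-3-(trimethylsilyl)prop-2-en-1-yl]oxy}silane; 4 N,N-dimethylformamide
Product: 6 (Z)-2-(TBSO-methyl)-3-(trimethylsilyl)prop-2-enal, via vinyllithium 5 (not isolated)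
Conditions: MeLi, THF, −78 to −40 °C; then 4, −78 to 0 °C; aq. NH4Cl
Reagents that add atoms: none
Why: Tin–lithium exchange occurs with retention at the sp2 carbon, and formylation of the alkenyllithium gives the enal whose carbonyl carbon is C3. The low temperature prevents loss of silanolate from the 2-lithioallyl ether.

Step 3
Reactants: 6 (Z)-2-(TBSO-methyl)-3-(trimethylsilyl)prop-2-enal; 7 2-allyl-4,4,5,5-tetramethyl-1,3,2-dioxaborolane
Product: 9 (1Z,3S)-2-(TBSO-methyl)-1-(trimethylsilyl)hexa-1,5-dien-3-ol, via borate ester 8 (not isolated)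
Conditions: (S)-TRIP (5 mol %), 4 Å MS, toluene, −30 °C; aq. NaHCO3
Reagents that add atoms: none
Why: Chiral phosphoric acid-catalysed allylboration through a closed six-membered transition state, a reaction that works well with conjugated aldehydes. The (S)-acid should send the allyl group to the Si face and give the 3S carbinol.

Step 4
Reactants: 9 (1Z,3S)-2-(TBSO-methyl)-1-(trimethylsilyl)hexa-1,5-dien-3-ol
Product: 10 (1Z,3S)-3-(TBSO)-2-(TBSO-methyl)-1-(trimethylsilyl)hexa-1,5-diene
Conditions: TBSOTf, 2,6-lutidine, CH2Cl2, −78 to 0 °C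
Reagents that add atoms: tert-butyldimethylsilyl trifluoromethanesulfonate, CC(C)(C)[Si](C)(C)OS(=O)(=O)C(F)(F)F
Why: Standard silylation of a hindered secondary allylic alcohol with the silyl triflate; no stereocentre is affected.

Step 5
Reactants: 10 (1Z,3S)-3-(TBSO)-2-(TBSO-methyl)-1-(trimethylsilyl)hexa-1,5-diene; 11 2-methylprop-2-enal
Product: 12 (2E,5S,6Z)-5-(TBSO)-6-(TBSO-methyl)-2-methyl-7-(trimethylsilyl)hepta-2,6-dienal
Conditions: 11 (5 equiv), second-generation Hoveyda–Grubbs catalyst RuCl2(H2IMes)(=CH-C6H4-2-OiPr) (5 mol %), CH2Cl2, 40 °C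
Reagents that add atoms: none
Why: Cross metathesis of a terminal olefin with an electron-poor 1,1-disubstituted partner should give mainly the E-trisubstituted enal, which fixes the 1(10)E geometry. The hindered trisubstituted vinylsilane does not take part.

Step 6
Reactants: 12 (2E,5S,6Z)-5-(TBSO)-6-(TBSO-methyl)-2-methyl-7-(trimethylsilyl)hepta-2,6-dienal
Product: 13 (2E,5S,6Z)-5-(TBSO)-6-(TBSO-methyl)-7-iodo-2-methylhepta-2,6-dienal
Conditions: N-iodosuccinimide, MeCN/ClCH2CN (4:1), 0 °C to rt, dark
Reagents that add atoms: N-iodosuccinimide, O=C1CCC(=O)N1I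
Why: Electrophilic ipso-iododesilylation of the vinylsilane proceeds with retention, so iodine ends cis to C3. It is placed here because the only other olefin is the deactivated enal.

Step 7
Reactants: 13 (2E,5S,6Z)-5-(TBSO)-6-(TBSO-methyl)-7-iodo-2-methylhepta-2,6-dienal; 14 methyltriphenylphosphonium bromide
Product: 16 (3E,6S,7Z)-6-(TBSO)-7-(TBSO-methyl)-8-iodo-3-methylocta-1,3,7-triene, via phosphorus ylide 15 (not isolated)
Conditions: 14, NaN(SiMe3)2, THF, 0 °C; then 13, −78 to 0 °C
Reagents that add atoms: none
Why: Wittig methylenation of the enal adds C8 as a terminal vinyl carbon; the alkenyl iodide and the silyl ethers are inert to the non-stabilised ylide at low temperature.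

Step 8
Reactants: 16 (3E,6S,7Z)-6-(TBSO)-7-(TBSO-methyl)-8-iodo-3-methylocta-1,3,7-triene
Product: 18 (3E,6S,7Z)-6-(TBSO)-7-(TBSO-methyl)-8-iodo-3-methylocta-3,7-dien-1-ol, via alkylborane 17 (not isolated)
Conditions: 9-BBN, THF, 0 °C to rt; then aq. NaOH, H2O2, 0 °C
Reagents that add atoms: hydrogen peroxide, OO
Why: The bulky borane adds anti-Markovnikov to the monosubstituted end of the diene only, leaving the trisubstituted olefins, and oxidation with retention gives the primary C8 alcohol. C9 thus becomes the methylene between C8 and C10 that an allyl addition could not deliver.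

Step 9
Reactants: 18 (3E,6S,7Z)-6-(TBSO)-7-(TBSO-methyl)-8-iodo-3-methylocta-3,7-dien-1-ol
Product: 19 (3E,6S,7Z)-6-(TBSO)-7-(TBSO-methyl)-8-iodo-3-methylocta-3,7-dienal
Conditions: Dess–Martin periodinane, NaHCO3, CH2Cl2, 0 °C to rt; used at once
Reagents that add atoms: none
Why: Buffered Dess–Martin oxidation gives the β,γ-unsaturated aldehyde without acid or base, so the olefin should not move into conjugation.

Step 10
Reactants: 20 but-2-yne-1,4-diol; 21 4-methoxybenzyl chloride
Product: 22 4-(PMBO)but-2-yn-1-ol
Conditions: 20 (3 equiv), NaH (1 equiv), Bu4NI (cat.), THF/DMF, 0 °C to rt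
Reagents that add atoms: none
Why: Williamson monoalkylation; the excess of the cheap diol suppresses the bis-ether.

Step 11
Reactants: 22 4-(PMBO)but-2-yn-1-ol
Product: 24 (Z)-3-iodo-4-(PMBO)but-2-en-1-ol, via alkenylaluminate 23 (not isolated)
Conditions: NaAlH2(OCH2CH2OCH3)2, THF, 0 °C to rt; then I2, −78 °C; aq. KNaC4H4O6
Reagents that add atoms: iodine, II
Why: Hydroxyl-directed trans-hydroalumination puts hydride on C7 and aluminium on C11 inside a five-membered chelate, and iodinolysis with retention gives the iodide cis to the C6 hydroxymethyl group.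

Step 12
Reactants: 24 (Z)-3-iodo-4-(PMBO)but-2-en-1-ol
Product: 25 (Z)-triethyl{[3-iodo-4-(PMBO)but-2-en-1-yl]oxy}silane
Conditions: Et3SiCl, imidazole, CH2Cl2, 0 °C
Reagents that add atoms: chlorotriethylsilane, CC[Si](Cl)(CC)CC
Why: Silylation of the primary alcohol; the triethylsilyl group is chosen because it can later be removed at C6 in the presence of the two TBS ethers.

Step 13
Reactants: 25 (Z)-triethyl{[3-iodo-4-(PMBO)but-2-en-1-yl]oxy}silane; 26 2-(iodomethyl)-4,4,5,5-tetramethyl-1,3,2-dioxaborolane
Product: 28 (E)-triethyl{[4-(PMBO)-3-(Bpin-methyl)but-2-en-1-yl]oxy}silane, via borylmethylzinc iodide 27 (not isolated)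
Conditions: 26, Zn dust, THF, rt; then 25, Pd(PPh3)4 (5 mol %), THF, 50 °C
Reagents that add atoms: none
Why: Negishi coupling of the borylmethylzinc reagent with the alkenyl iodide is stereoretentive and gives the allylboronate in which the C6 carbon is cis to the CH2B carbon (a Z-crotyl-type reagent). No alkenyllithium is involved, so silyl migration from oxygen to carbon is avoided.

Step 14
Reactants: 19 (3E,6S,7Z)-6-(TBSO)-7-(TBSO-methyl)-8-iodo-3-methylocta-3,7-dienal; 28 (E)-triethyl{[4-(PMBO)-3-(Bpin-methyl)but-2-en-1-yl]oxy}silane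
Product: 30 (3S,4R,6E,9S,10Z)-9-(TBSO)-10-(TBSO-methyl)-11-iodo-2-(PMBO-methyl)-6-methyl-3-(TESO-methyl)undeca-1,6,10-trien-4-ol, via borate ester 29 (not isolated)
Conditions: (S)-TRIP (10 mol %), 4 Å MS, toluene, −30 °C; aq. NaHCO3
Reagents that add atoms: none
Why: Allylboration through a chair transition state in which the γ-substituent of the Z-configured boronate is axial, which gives the syn relation of the C6 carbon and O8 (7S,8R here). The chiral acid selects the Si face of the aldehyde, so the remote C3 centre plays no part. The new bond is C7–C8 and the double bond moves to C11=C13.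

Step 15
Reactants: 30 (3S,4R,6E,9S,10Z)-9-(TBSO)-10-(TBSO-methyl)-11-iodo-2-(PMBO-methyl)-6-methyl-3-(TESO-methyl)undeca-1,6,10-trien-4-ol; 31 2-methylpropanoyl chloride
Product: 32 (3S,4R,6E,9S,10Z)-9-(TBSO)-10-(TBSO-methyl)-11-iodo-2-(PMBO-methyl)-6-methyl-3-(TESO-methyl)undeca-1,6,10-trien-4-yl 2-methylpropanoate
Conditions: 31, pyridine, DMAP (cat.), CH2Cl2, 0 °C to rt
Reagents that add atoms: none
Why: Acylation of the secondary alcohol by the acylpyridinium ion; it is done before epoxidation so that the C8 oxygen is never free next to the epoxide.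

Step 16
Reactants: 32 (3S,4R,6E,9S,10Z)-9-(TBSO)-10-(TBSO-methyl)-11-iodo-2-(PMBO-methyl)-6-methyl-3-(TESO-methyl)undeca-1,6,10-trien-4-yl 2-methylpropanoate
Product: 33 (3S,4R)-5-{(2R,3R)-3-[(2S,3Z)-2-(TBSO)-3-(TBSO-methyl)-4-iodobut-3-en-1-yl]-2-methyloxiran-2-yl}-2-(PMBO-methyl)-3-(TESO-methyl)pent-1-en-4-yl 2-methylpropanoate
Conditions: D-fructose-derived Shi ketone (0.3 equiv), KHSO5 (as 2KHSO5·KHSO4·K2SO4), K2CO3, Bu4NHSO4, MeCN/CH2(OMe)2–aq. Na2B4O7/Na2EDTA (pH 10.5), 0 °C
Reagents that add atoms: potassium peroxymonosulfate, [K+].OOS(=O)(=O)[O-]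
Why: Shi epoxidation: the chiral dioxirane attacks the electron-rich 1(10)E olefin through a spiro transition state, and the face this ketone selects on trans and trisubstituted olefins corresponds to the 1R,10R epoxide. The iodoolefin (electron-poor, flanked by two silyloxy carbons) and the 1,1-disubstituted C11=C13 olefin should react more slowly.

Step 17
Reactants: 33 (3S,4R)-5-{(2R,3R)-3-[(2S,3Z)-2-(TBSO)-3-(TBSO-methyl)-4-iodobut-3-en-1-yl]-2-methyloxiran-2-yl}-2-(PMBO-methyl)-3-(TESO-methyl)pent-1-en-4-yl 2-methylpropanoate
Product: 34 (3S,4R)-5-{(2R,3R)-3-[(2S,3Z)-2-(TBSO)-3-(TBSO-methyl)-4-iodobut-3-en-1-yl]-2-methyloxiran-2-yl}-3-(hydroxymethyl)-2-(PMBO-methyl)pent-1-en-4-yl 2-methylpropanoate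
Conditions: HF·pyridine, excess pyridine, THF, 0 °C
Reagents that add atoms: none
Why: A primary triethylsilyl ether is cleaved by buffered HF·pyridine much faster than primary or secondary TBS ethers. The excess pyridine should keep the epoxide closed and the ester on O8.

Step 18
Reactants: 34 (3S,4R)-5-{(2R,3R)-3-[(2S,3Z)-2-(TBSO)-3-(TBSO-methyl)-4-iodobut-3-en-1-yl]-2-methyloxiran-2-yl}-3-(hydroxymethyl)-2-(PMBO-methyl)pent-1-en-4-yl 2-methylpropanoate
Product: 35 (3R,4R)-5-{(2R,3R)-3-[(2S,3Z)-2-(TBSO)-3-(TBSO-methyl)-4-iodobut-3-en-1-yl]-2-methyloxiran-2-yl}-3-formyl-2-(PMBO-methyl)pent-1-en-4-yl 2-methylpropanoate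
Conditions: Dess–Martin periodinane, NaHCO3, CH2Cl2, 0 °C; used at once without chromatography
Reagents that add atoms: none
Why: Buffered Dess–Martin oxidation is neither acidic nor basic, which matters because the C7–H of 35 is allylic and α to the aldehyde and the ester is β to it. The C7 descriptor changes to R only because the priorities change.

Step 19
Reactants: 35 (3R,4R)-5-{(2R,3R)-3-[(2S,3Z)-2-(TBSO)-3-(TBSO-methyl)-4-iodobut-3-en-1-yl]-2-methyloxiran-2-yl}-3-formyl-2-(PMBO-methyl)pent-1-en-4-yl 2-methylpropanoate
Product: 37 (1R,3S,4Z,6R,7S,8R,10R)-3,15-bis(TBSO)-1,10-epoxy-6-hydroxy-12-(PMBO)germacra-4,11(13)-dien-8-yl 2-methylpropanoate, via alkenylchromium species 36 (not isolated)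
Conditions: CrCl2 (15 equiv), NiCl2 (1 mol % of the CrCl2), degassed DMSO/THF, rt, slow addition of 35 (final 2 mM); aq. sodium serinate work-up
Reagents that add atoms: none
Why: Zerovalent nickel, formed in situ from NiCl2 and CrCl2, inserts into the C5–I bond with retention; transmetalation gives the trivalent alkenylchromium species 36, which is weakly basic, strongly oxophilic and adds to the aldehyde only. This is the Nozaki–Hiyama–Kishi reaction in intramolecular form, and the closest known reaction type is the Ni/Cr-mediated closure of medium and large carbocycles from iodoalkenyl aldehydes. The ten-membered ring closes by 10-exo-trig attack of C5 on the C6 carbonyl carbon; the Z iodide already holds C3 and C6 on the same side of C4=C5, and the epoxide and the olefin remove rotors from the chain, while high dilution and slow addition hold back intermolecular coupling. The new C6 centre is controlled by C7 inside the cyclic transition state: the C5–C6–C7–C8 torsion must be gauche in the ring, so C5 approaches anti to the C11 branch, and the chromium-bound oxygen is expected to lie beside H7 and away from the C8 ester branch, an arrangement that resembles the trans-fused product and gives the 6R alcohol (H6 anti to H7). An open-chain Felkin–Anh reading with the C11 branch as the perpendicular group would place the oxygen next to C8 and give the 6-epimer, so the facial sense is not regarded as secure (see the fallback). The chemoselectivity needed is addition to the aldehyde in the presence of the isobutyrate, the epoxide, the benzyl ether and the silyl ethers, and the low basicity of the chromium reagent also spares the doubly activated C7–H and the β-acyloxy group. The olefin geometry is carried over from the iodide.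

Step 20
Reactants: 37 (1R,3S,4Z,6R,7S,8R,10R)-3,15-bis(TBSO)-1,10-epoxy-6-hydroxy-12-(PMBO)germacra-4,11(13)-dien-8-yl 2-methylpropanoate
Product: 38 (1R,3S,4Z,6R,7S,8R,10R)-3,15-bis(TBSO)-1,10-epoxy-6,12-dihydroxygermacra-4,11(13)-dien-8-yl 2-methylpropanoate
Conditions: DDQ, CH2Cl2/pH 7 phosphate buffer (10:1), 0 °C
Reagents that add atoms: none
Why: Oxidative cleavage of the 4-methoxybenzyl ether by electron transfer to DDQ and hydrolysis of the oxocarbenium ion. The buffer protects the epoxide, and the electron-rich ether should react faster than the allylic alcohol.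

Step 21
Reactants: 38 (1R,3S,4Z,6R,7S,8R,10R)-3,15-bis(TBSO)-1,10-epoxy-6,12-dihydroxygermacra-4,11(13)-dien-8-yl 2-methylpropanoate
Product: 41 (1R,3S,4Z,6R,7R,8R,10R)-3,15-bis(TBSO)-1,10-epoxy-8-(2-methylpropanoyloxy)germacra-4,11(13)-dien-12,6-olide, via hydroxy enal 39 (not isolated), via lactol 40 (not isolated)
Conditions: TEMPO (0.2 equiv), PhI(OAc)2 (3 equiv), CH2Cl2, rt
Reagents that add atoms: none
Why: Oxidative lactonisation of a 2-methylene-1,4-diol: the oxoammonium ion from TEMPO oxidises the unhindered primary allylic C12 alcohol faster than the hindered secondary C6 alcohol, the enal is trapped by the C6 hydroxyl as the lactol, and the lactol is oxidised to the lactone. This oxidant is preferred to MnO2 because C6 is also an allylic alcohol. C6 and C7 are untouched, so the trans fusion follows from step 19.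

Step 22
Reactants: 41 (1R,3S,4Z,6R,7R,8R,10R)-3,15-bis(TBSO)-1,10-epoxy-8-(2-methylpropanoyloxy)germacra-4,11(13)-dien-12,6-olide
Product: 42 (1R,3S,4Z,6R,7R,8R,10R)-1,10-epoxy-3,15-dihydroxy-8-(2-methylpropanoyloxy)germacra-4,11(13)-dien-12,6-olide
Conditions: HF·pyridine, excess pyridine, THF, 0 °C to rt
Reagents that add atoms: none
Why: Fluoride-assisted cleavage of both TBS ethers. The medium is buffered and cold because the liberated C3 hydroxyl could open the epoxide across the ring, and basic fluoride would attack the methylene lactone or move the ester.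

## Compound list

1 | tert-butyldimethyl(prop-2-yn-1-yloxy)silane | C#CCO[Si](C)(C)C(C)(C)C | starting material
2 | trimethyl(tributylstannyl)silane | C[Si](C)(C)[Sn](CCCC)(CCCC)CCCC | starting material
3 | (Z)-tert-butyldimethyl{[2-(tributylstannyl)-3-(trimethylsilyl)prop-2-en-1-yl]oxy}silane | C[Si](C)(C)/C=C(/CO[Si](C)(C)C(C)(C)C)[Sn](CCCC)(CCCC)CCCC | intermediate
4 | N,N-dimethylformamide | CN(C)C=O | starting material
5 | (E)-[3-(TBSO)-1-(trimethylsilyl)prop-1-en-2-yl]lithium | C[Si](C)(C)/C=C(/CO[Si](C)(C)C(C)(C)C)[Li] | intermediate (not isolated)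
6 | (Z)-2-(TBSO-methyl)-3-(trimethylsilyl)prop-2-enal | C[Si](C)(C)/C=C(/CO[Si](C)(C)C(C)(C)C)C=O | intermediate
7 | 2-allyl-4,4,5,5-tetramethyl-1,3,2-dioxaborolane | C=CCB1OC(C)(C)C(C)(C)O1 | starting material
8 | O-Bpin borate ester of 9 | C[Si](C)(C)/C=C(/CO[Si](C)(C)C(C)(C)C)[C@@H](OB1OC(C)(C)C(C)(C)O1)CC=C | intermediate (not isolated)
9 | (1Z,3S)-2-(TBSO-methyl)-1-(trimethylsilyl)hexa-1,5-dien-3-ol | C[Si](C)(C)/C=C(/CO[Si](C)(C)C(C)(C)C)[C@@H](O)CC=C | intermediate
10 | (1Z,3S)-3-(TBSO)-2-(TBSO-methyl)-1-(trimethylsilyl)hexa-1,5-diene | C[Si](C)(C)/C=C(/CO[Si](C)(C)C(C)(C)C)[C@@H](O[Si](C)(C)C(C)(C)C)CC=C | intermediate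
11 | 2-methylprop-2-enal (methacrolein) | C=C(C)C=O | starting material
12 | (2E,5S,6Z)-5-(TBSO)-6-(TBSO-methyl)-2-methyl-7-(trimethylsilyl)hepta-2,6-dienal | C[Si](C)(C)/C=C(/CO[Si](C)(C)C(C)(C)C)[C@@H](O[Si](C)(C)C(C)(C)C)C/C=C(\C)C=O | intermediate
13 | (2E,5S,6Z)-5-(TBSO)-6-(TBSO-methyl)-7-iodo-2-methylhepta-2,6-dienal | I/C=C(/CO[Si](C)(C)C(C)(C)C)[C@@H](O[Si](C)(C)C(C)(C)C)C/C=C(\C)C=O | intermediate
14 | methyltriphenylphosphonium bromide | C[P+](c1ccccc1)(c1ccccc1)c1ccccc1.[Br-] | starting material
15 | methylidenetriphenylphosphorane | C=P(c1ccccc1)(c1ccccc1)c1ccccc1 | intermediate (not isolated)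
16 | (3E,6S,7Z)-6-(TBSO)-7-(TBSO-methyl)-8-iodo-3-methylocta-1,3,7-triene | I/C=C(/CO[Si](C)(C)C(C)(C)C)[C@@H](O[Si](C)(C)C(C)(C)C)C/C=C(\C)C=C | intermediate
17 | B-alkyl-9-borabicyclo[3.3.1]nonane from 16 (boron on C8) | I/C=C(/CO[Si](C)(C)C(C)(C)C)[C@@H](O[Si](C)(C)C(C)(C)C)C/C=C(\C)CCB1C2CCCC1CCC2 | intermediate (not isolated)
18 | (3E,6S,7Z)-6-(TBSO)-7-(TBSO-methyl)-8-iodo-3-methylocta-3,7-dien-1-ol | I/C=C(/CO[Si](C)(C)C(C)(C)C)[C@@H](O[Si](C)(C)C(C)(C)C)C/C=C(\C)CCO | intermediate
19 | (3E,6S,7Z)-6-(TBSO)-7-(TBSO-methyl)-8-iodo-3-methylocta-3,7-dienal | I/C=C(/CO[Si](C)(C)C(C)(C)C)[C@@H](O[Si](C)(C)C(C)(C)C)C/C=C(\C)CC=O | intermediate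
20 | but-2-yne-1,4-diol | OCC#CCO | starting material
21 | 4-methoxybenzyl chloride | COc1ccc(CCl)cc1 | starting material
22 | 4-(PMBO)but-2-yn-1-ol | OCC#CCOCc1ccc(OC)cc1 | intermediate
23 | sodium 2,2-bis(2-methoxyethoxy)-3-(PMBO-methyl)-2,5-dihydro-1,2-oxaaluminol-2-uide (cyclic alkenylaluminate) | [Na+].COCCO[Al-]1(OCCOC)OCC=C1COCc1ccc(OC)cc1 | intermediate (not isolated)
24 | (Z)-3-iodo-4-(PMBO)but-2-en-1-ol | OC/C=C(\I)COCc1ccc(OC)cc1 | intermediate
25 | (Z)-triethyl{[3-iodo-4-(PMBO)but-2-en-1-yl]oxy}silane | CC[Si](CC)(CC)OC/C=C(\I)COCc1ccc(OC)cc1 | intermediate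
26 | 2-(iodomethyl)-4,4,5,5-tetramethyl-1,3,2-dioxaborolane | ICB1OC(C)(C)C(C)(C)O1 | starting material
27 | iodo[(Bpin)methyl]zinc | I[Zn]CB1OC(C)(C)C(C)(C)O1 | intermediate (not isolated)
28 | (E)-triethyl{[4-(PMBO)-3-(Bpin-methyl)but-2-en-1-yl]oxy}silane (C6 carbon cis to the CH2B carbon) | CC[Si](CC)(CC)OC/C=C(\CB1OC(C)(C)C(C)(C)O1)COCc1ccc(OC)cc1 | intermediate
29 | O-Bpin borate ester of 30 | CC[Si](CC)(CC)OC[C@H](C(=C)COCc1ccc(OC)cc1)[C@H](OB1OC(C)(C)C(C)(C)O1)C/C(C)=C/C[C@H](O[Si](C)(C)C(C)(C)C)/C(CO[Si](C)(C)C(C)(C)C)=C\I | intermediate (not isolated)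
30 | (3S,4R,6E,9S,10Z)-9-(TBSO)-10-(TBSO-methyl)-11-iodo-2-(PMBO-methyl)-6-methyl-3-(TESO-methyl)undeca-1,6,10-trien-4-ol | CC[Si](CC)(CC)OC[C@H](C(=C)COCc1ccc(OC)cc1)[C@H](O)C/C(C)=C/C[C@H](O[Si](C)(C)C(C)(C)C)/C(CO[Si](C)(C)C(C)(C)C)=C\I | intermediate
31 | 2-methylpropanoyl chloride (isobutyryl chloride) | CC(C)C(Cl)=O | starting material
32 | (3S,4R,6E,9S,10Z)-9-(TBSO)-10-(TBSO-methyl)-11-iodo-2-(PMBO-methyl)-6-methyl-3-(TESO-methyl)undeca-1,6,10-trien-4-yl 2-methylpropanoate | CC[Si](CC)(CC)OC[C@H](C(=C)COCc1ccc(OC)cc1)[C@H](OC(=O)C(C)C)C/C(C)=C/C[C@H](O[Si](C)(C)C(C)(C)C)/C(CO[Si](C)(C)C(C)(C)C)=C\I | intermediate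
33 | (3S,4R)-5-{(2R,3R)-3-[(2S,3Z)-2-(TBSO)-3-(TBSO-methyl)-4-iodobut-3-en-1-yl]-2-methyloxiran-2-yl}-2-(PMBO-methyl)-3-(TESO-methyl)pent-1-en-4-yl 2-methylpropanoate | CC[Si](CC)(CC)OC[C@H](C(=C)COCc1ccc(OC)cc1)[C@H](OC(=O)C(C)C)C[C@@]1(C)O[C@@H]1C[C@H](O[Si](C)(C)C(C)(C)C)/C(CO[Si](C)(C)C(C)(C)C)=C\I | intermediate
34 | (3S,4R)-5-{(2R,3R)-3-[(2S,3Z)-2-(TBSO)-3-(TBSO-methyl)-4-iodobut-3-en-1-yl]-2-methyloxiran-2-yl}-3-(hydroxymethyl)-2-(PMBO-methyl)pent-1-en-4-yl 2-methylpropanoate | OC[C@H](C(=C)COCc1ccc(OC)cc1)[C@H](OC(=O)C(C)C)C[C@@]1(C)O[C@@H]1C[C@H](O[Si](C)(C)C(C)(C)C)/C(CO[Si](C)(C)C(C)(C)C)=C\I | intermediate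
35 | (3R,4R)-5-{(2R,3R)-3-[(2S,3Z)-2-(TBSO)-3-(TBSO-methyl)-4-iodobut-3-en-1-yl]-2-methyloxiran-2-yl}-3-formyl-2-(PMBO-methyl)pent-1-en-4-yl 2-methylpropanoate (open-chain epoxy aldehyde with Z-alkenyl iodide) | O=C[C@H](C(=C)COCc1ccc(OC)cc1)[C@H](OC(=O)C(C)C)C[C@@]1(C)O[C@@H]1C[C@H](O[Si](C)(C)C(C)(C)C)/C(CO[Si](C)(C)C(C)(C)C)=C\I | intermediate
36 | alkenylchromium dichloride derived from 35 (trivalent chromium on C5) | O=C[C@H](C(=C)COCc1ccc(OC)cc1)[C@H](OC(=O)C(C)C)C[C@@]1(C)O[C@@H]1C[C@H](O[Si](C)(C)C(C)(C)C)/C(CO[Si](C)(C)C(C)(C)C)=C\[Cr](Cl)Cl | intermediate (not isolated)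
37 | (1R,3S,4Z,6R,7S,8R,10R)-3,15-bis(TBSO)-1,10-epoxy-6-hydroxy-12-(PMBO)germacra-4,11(13)-dien-8-yl 2-methylpropanoate | C=C(COCc2ccc(OC)cc2)[C@H]1[C@H](O)/C=C(/CO[Si](C)(C)C(C)(C)C)[C@@H](O[Si](C)(C)C(C)(C)C)C[C@H]2O[C@]2(C)C[C@H]1OC(=O)C(C)C | intermediate
38 | (1R,3S,4Z,6R,7S,8R,10R)-3,15-bis(TBSO)-1,10-epoxy-6,12-dihydroxygermacra-4,11(13)-dien-8-yl 2-methylpropanoate | C=C(CO)[C@H]1[C@H](O)/C=C(/CO[Si](C)(C)C(C)(C)C)[C@@H](O[Si](C)(C)C(C)(C)C)C[C@H]2O[C@]2(C)C[C@H]1OC(=O)C(C)C | intermediate
39 | (1R,3S,4Z,6R,7S,8R,10R)-3,15-bis(TBSO)-1,10-epoxy-6-hydroxy-12-oxogermacra-4,11(13)-dien-8-yl 2-methylpropanoate | C=C(C=O)[C@H]1[C@H](O)/C=C(/CO[Si](C)(C)C(C)(C)C)[C@@H](O[Si](C)(C)C(C)(C)C)C[C@H]2O[C@]2(C)C[C@H]1OC(=O)C(C)C | intermediate (not isolated)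
40 | lactol of 39 (6,12-epoxy-12-hydroxy, C12 configuration undefined) | C=C1C(O)O[C@@H]2/C=C(/CO[Si](C)(C)C(C)(C)C)[C@@H](O[Si](C)(C)C(C)(C)C)C[C@H]3O[C@]3(C)C[C@@H](OC(=O)C(C)C)[C@@H]12 | intermediate (not isolated)
41 | (1R,3S,4Z,6R,7R,8R,10R)-3,15-bis(TBSO)-1,10-epoxy-8-(2-methylpropanoyloxy)germacra-4,11(13)-dien-12,6-olide | C=C1C(=O)O[C@@H]2/C=C(/CO[Si](C)(C)C(C)(C)C)[C@@H](O[Si](C)(C)C(C)(C)C)C[C@H]3O[C@]3(C)C[C@@H](OC(=O)C(C)C)[C@@H]12 | intermediate
42 | (1R,3S,4Z,6R,7R,8R,10R)-1,10-epoxy-3,15-dihydroxy-8-(2-methylpropanoyloxy)germacra-4,11(13)-dien-12,6-olide | C=C1C(=O)O[C@@H]2/C=C(/CO)[C@@H](O)C[C@H]3O[C@]3(C)C[C@@H](OC(=O)C(C)C)[C@@H]12 | target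

## Step count and least certain steps

Total step count: 22. Longest linear sequence: 18 steps (steps 1–9 and 14–22); the allylboronate 28 takes 4 steps (10–13).

**Step 19 (key step).** Two processes are most likely to go wrong. The first is addition to the wrong face of the C6 aldehyde, because the ring conformation, not a simple open-chain model, decides where the chromium-bound oxygen lies. The second is intermolecular coupling or reduction of the C–I bond, because a strained ten-membered ring closes slowly; epimerisation at C7 or loss of isobutyrate would follow if the aldehyde waits too long. The fallback separates ring formation from stereocontrol. It sets out from 35, which is cyclised as before. If the product is mainly the C6-epimeric alcohol F1, the alcohol is oxidised (Dess–Martin periodinane, NaHCO3) to the ten-membered C6 ketone F2. Reduction of the enone F2 from its exposed face, with the Corey–Bakshi–Shibata oxazaborolidine–borane reagent of the appropriate hand or NaBH4/CeCl3 at −78 °C, returns to the route at 37.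

**Step 14.** The likely failure is insufficient facial discrimination by the acid catalyst, because the aldehyde is aliphatic and enolisable and the boronate carries substituents on both its β- and γ-carbons. This would give the 7,8-syn diastereomer of opposite absolute configuration, and slow addition would let the aldehyde slip into conjugation. The fallback replaces catalytic control by a stoichiometric chiral boronate. It sets out from 25: iodine–lithium exchange (t-BuLi, Et2O, −78 °C), capture with ClCH2B(OiPr)2 (1,2-shift on boron) and ester exchange with diisopropyl (R,R)-tartrate give the tartrate allylboronate F3. Its uncatalysed reaction with 19 (toluene, 4 Å MS, −78 °C) should add to the Si face through the same chair and comes back at 30.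

**Step 16.** The likely failures are competing epoxidation of the 1,1-disubstituted C11=C13 olefin, incomplete facial control, or slow hydrolysis of the ester in the basic buffer. The fallback epoxidises before the second olefin-bearing fragment is attached. It sets out from 18: Shi epoxidation under the same conditions gives the epoxy alcohol F4, in which the only other olefin is the deactivated iodoolefin. Buffered Dess–Martin oxidation gives the epoxy aldehyde F5, which must be used cold and at once because a β,γ-epoxy aldehyde eliminates easily. Allylboration with 28 under (S)-TRIP gives the epoxy homoallylic alcohol F6, and acylation with 31 returns to the route at 33.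

**Step 22.** The likely failure is transannular opening of the epoxide by the C3 hydroxyl as it is set free in the acidic fluoride medium, or acyl migration. The fallback introduces the epoxide last. It sets out from 32 and runs the same operations without step 16:
- buffered HF·pyridine gives the primary alcohol F7;
- Dess–Martin oxidation gives the aldehyde F8;
- Ni/Cr ring closure gives the macrocyclic triene alcohol F9;
- DDQ gives the diol F10;
- TEMPO/PhI(OAc)2 gives the triene lactone F11;
- HF·pyridine, now without an epoxide in the molecule, gives the dihydroxy triene lactone F12.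

Shi epoxidation of F12 should then oxidise the 1(10) olefin (the lactone methylene is electron-poor and C4=C5 is deactivated by two allylic hydroxyls) and arrive at 42.

## Further compounds

F1 | step 19 | C6 epimer of 37, (1R,3S,4Z,6S,7S,8R,10R)-3,15-bis(TBSO)-1,10-epoxy-6-hydroxy-12-(PMBO)germacra-4,11(13)-dien-8-yl 2-methylpropanoate | C=C(COCc2ccc(OC)cc2)[C@H]1[C@@H](O)/C=C(/CO[Si](C)(C)C(C)(C)C)[C@@H](O[Si](C)(C)C(C)(C)C)C[C@H]2O[C@]2(C)C[C@H]1OC(=O)C(C)C
F2 | step 19 | ten-membered C6 ketone, 3,15-bis(TBSO)-1,10-epoxy-6-oxo-12-(PMBO)germacra-4,11(13)-dien-8-yl 2-methylpropanoate | C=C(COCc2ccc(OC)cc2)[C@H]1C(=O)/C=C(/CO[Si](C)(C)C(C)(C)C)[C@@H](O[Si](C)(C)C(C)(C)C)C[C@H]2O[C@]2(C)C[C@H]1OC(=O)C(C)C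
F3 | step 14 | diisopropyl (4R,5R)-2-[(E)-2-(PMBO-methyl)-4-(TESO)but-2-en-1-yl]-1,3,2-dioxaborolane-4,5-dicarboxylate (tartrate allylboronate) | CC[Si](CC)(CC)OC/C=C(\CB1O[C@@H](C(=O)OC(C)C)[C@H](C(=O)OC(C)C)O1)COCc1ccc(OC)cc1
F4 | step 16 | epoxy alcohol, 2-{(2R,3R)-3-[(2S,3Z)-2-(TBSO)-3-(TBSO-methyl)-4-iodobut-3-en-1-yl]-2-methyloxiran-2-yl}ethanol | I/C=C(/CO[Si](C)(C)C(C)(C)C)[C@@H](O[Si](C)(C)C(C)(C)C)C[C@H]1O[C@]1(C)CCO
F5 | step 16 | epoxy aldehyde, 2-{(2R,3R)-3-[(2S,3Z)-2-(TBSO)-3-(TBSO-methyl)-4-iodobut-3-en-1-yl]-2-methyloxiran-2-yl}acetaldehyde | I/C=C(/CO[Si](C)(C)C(C)(C)C)[C@@H](O[Si](C)(C)C(C)(C)C)C[C@H]1O[C@]1(C)CC=O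
F6 | step 16 | epoxy homoallylic alcohol (33 with free C8 hydroxyl) | CC[Si](CC)(CC)OC[C@H](C(=C)COCc1ccc(OC)cc1)[C@H](O)C[C@@]1(C)O[C@@H]1C[C@H](O[Si](C)(C)C(C)(C)C)/C(CO[Si](C)(C)C(C)(C)C)=C\I
F7 | step 22 | primary alcohol without epoxide (32 with free C6 hydroxyl) | OC[C@H](C(=C)COCc1ccc(OC)cc1)[C@H](OC(=O)C(C)C)C/C(C)=C/C[C@H](O[Si](C)(C)C(C)(C)C)/C(CO[Si](C)(C)C(C)(C)C)=C\I
F8 | step 22 | aldehyde without epoxide (1(10)E-olefin analogue of 35) | O=C[C@H](C(=C)COCc1ccc(OC)cc1)[C@H](OC(=O)C(C)C)C/C(C)=C/C[C@H](O[Si](C)(C)C(C)(C)C)/C(CO[Si](C)(C)C(C)(C)C)=C\I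
F9 | step 22 | macrocyclic triene alcohol (1(10)E-olefin analogue of 37) | C=C(COCc2ccc(OC)cc2)[C@H]1[C@H](O)/C=C(/CO[Si](C)(C)C(C)(C)C)[C@@H](O[Si](C)(C)C(C)(C)C)C/C=C(\C)C[C@H]1OC(=O)C(C)C
F10 | step 22 | macrocyclic triene diol (1(10)E-olefin analogue of 38) | C=C(CO)[C@H]1[C@H](O)/C=C(/CO[Si](C)(C)C(C)(C)C)[C@@H](O[Si](C)(C)C(C)(C)C)C/C=C(\C)C[C@H]1OC(=O)C(C)C
F11 | step 22 | triene lactone, 3,15-bis(TBSO)-8-(2-methylpropanoyloxy)germacra-1(10)E,4Z,11(13)-trien-12,6-olide | C=C1C(=O)O[C@@H]2/C=C(/CO[Si](C)(C)C(C)(C)C)[C@@H](O[Si](C)(C)C(C)(C)C)C/C=C(\C)C[C@@H](OC(=O)C(C)C)[C@@H]12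
F12 | step 22 | dihydroxy triene lactone, 3,15-dihydroxy-8-(2-methylpropanoyloxy)germacra-1(10)E,4Z,11(13)-trien-12,6-olide | C=C1C(=O)O[C@@H]2/C=C(/CO)[C@@H](O)C/C=C(\C)C[C@@H](OC(=O)C(C)C)[C@@H]12
A1 | alternative 1 | ten-membered dienone ester | O=C1/C=C(/C(=O)OC)CC/C=C(\C)C[C@@H](O[Si](C)(C)C(C)(C)C)C1
A2 | alternative 1 | tricyclic cyclobutane photoadduct (one cis-anti-cis diastereomer drawn) | O=C1C[C@H](O[Si](C)(C)C(C)(C)C)C[C@]2(C)[C@H]1[C@@]1(C(=O)OC)CC[C@@H]21
A3 | alternative 2 | bis-silyl ether of the target (identical with 41) | C=C1C(=O)O[C@@H]2/C=C(/CO[Si](C)(C)C(C)(C)C)[C@@H](O[Si](C)(C)C(C)(C)C)C[C@H]3O[C@]3(C)C[C@@H](OC(=O)C(C)C)[C@@H]12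
A4 | alternative 2 | ten-membered trans-2-ethynyl alcohol | C#C[C@H]1[C@H](O)/C=C(/CO[Si](C)(C)C(C)(C)C)[C@@H](O[Si](C)(C)C(C)(C)C)C[C@H]2O[C@]2(C)C[C@H]1OC(=O)C(C)C
A5 | alternative 3 | ten-membered 4Z,1(10)E-dienone with C8 silyl group | O=C1/C=C(C)\[C@@H](O[Si](C)(C)C(C)(C)C)C/C=C(C)/C[C@@H]([Si](C)(C)c2ccccc2)C1
A6 | alternative 3 | divinylcyclohexenol (trans isopropenyl and E-silylvinyl groups) | C=C(C)[C@H]1C[C@H](O[Si](C)(C)C(C)(C)C)C(C)=C[C@]1(O)/C=C/[Si](C)(C)c1ccccc1
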